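**Retrosynthetic overview**
- Target 36 comes from methyl ester 34 by saponification in the last step.
- The plan rests on ring A (chroman C4a, C5, C6, C7, C8, C8a): it is hexasubstituted and carries oxygen on the alternate carbons C5 (OH), C7 (OMe) and C8a (ring O). It is cut at C5–C6, C7–C8 and C4a–C5 into the ring-fused 3-alkoxycyclobutenone 29 and the methoxyalkyne 13.
- 29 comes from monocyclic 3-ethoxycyclobutenone 27 by intramolecular alkoxy exchange (pyran ring); 27 comes from a ketene–ethoxyalkyne [2+2] (acid 20 plus alkyne 24). C2 and C3 derive from methyl (S)-3-hydroxybutanoate by Fráter–Seebach methylation.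
- 13 comes from α-methoxy ketone 10 by enol triflate formation and elimination; its stereocentre is set by an Evans alkylation.
- Ring order: four-membered ring, then pyran ring, then ring A.

Key step: step 16

Remark on the chemistry: C4 of cyclobutenones 27 and 28 (C6, the ring-fusion carbon, of 29) forms without control and is carried as an epimer mixture; it becomes aromatic C4a in step 16. Metalated intermediates are drawn as ion pairs or with a C–Li bond.

**Route**

Step 1
Reactants: 1 (S)-4-benzyloxazolidin-2-one; 2 pentanoyl chloride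
Product: 3 (S)-4-benzyl-3-pentanoyloxazolidin-2-one
Conditions: Et3N, DMAP (cat.), CH2Cl2, 0 °C to rt
Reagents that add atoms: none
Why: DMAP-catalysed N-acylation of the oxazolidinone by the acid chloride is a standard imide formation and creates no stereocentre.

Step 2
Reactants: 3 (S)-4-benzyl-3-pentanoyloxazolidin-2-one; 4 methyl bromoacetate
Product: 6 methyl (3R)-3-{[(4S)-4-benzyl-2-oxo-1,3-oxazolidin-3-yl]carbonyl}hexanoate, via sodium enolate 5 (not isolated)
Conditions: NaN(SiMe3)2, THF, −78 °C; then 4, −78 to −40 °C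
Reagents that add atoms: none
Why: Evans asymmetric alkylation, in which the chelated sodium Z-enolate is alkylated by the reactive bromoacetate on the face opposite the benzyl group, setting the (R) centre that becomes the side-chain stereocentre.

Step 3
Reactants: 6 methyl (3R)-3-{[(4S)-4-benzyl-2-oxo-1,3-oxazolidin-3-yl]carbonyl}hexanoate
Product: 7 (2R)-2-(2-methoxy-2-oxoethyl)pentanoic acid
Conditions: LiOH, H2O2, THF/H2O, 0 °C; then Na2SO3; HCl to pH 2
Reagents that add atoms: hydrogen peroxide (OO)
Why: Hydroperoxide cleavage of the exocyclic imide carbonyl (Evans auxiliary removal) should be much faster at 0 °C than hydroxide attack on the methyl ester, so the half ester is released without touching the α-stereocentre.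

Step 4
Reactants: 7 (2R)-2-(2-methoxy-2-oxoethyl)pentanoic acid
Product: 9 methyl (3R)-3-(2-diazoacetyl)hexanoate, via mixed anhydride 8 (not isolated)
Conditions: iBuOCOCl, N-methylmorpholine, THF, −15 °C; then CH2N2, Et2O, 0 °C to rt
Reagents that add atoms: diazomethane (C=[N+]=[N-])
Why: Acylation of diazomethane by a mixed carbonic anhydride (first stage of the Arndt–Eistert sequence) is chosen over the acid chloride so that the ester and the activated carboxyl of this succinate cannot exchange, and it leaves the α-stereocentre intact.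

Step 5
Reactants: 9 methyl (3R)-3-(2-diazoacetyl)hexanoate
Product: 10 methyl (3R)-3-(2-methoxyacetyl)hexanoate
Conditions: Rh2(OAc)4 (1 mol %), MeOH/CH2Cl2, rt
Reagents that add atoms: methanol (CO)
Why: Dirhodium carbenoid O–H insertion into methanol under neutral conditions should give the α-methoxy ketone, the large excess of methanol outrunning any intramolecular reaction of the carbenoid.

Step 6
Reactants: 10 methyl (3R)-3-(2-methoxyacetyl)hexanoate
Product: 12 methyl (3R)-3-[(Z)-2-methoxy-1-(trifluoromethylsulfonyloxy)ethenyl]hexanoate, via lithium enolate 11 (not isolated)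
Conditions: LiN(SiMe3)2, THF, −78 °C; then N-(5-chloropyridin-2-yl)triflimide, −78 °C; NH4Cl
Reagents that add atoms: N-(5-chloropyridin-2-yl)-1,1,1-trifluoro-N-(trifluoromethylsulfonyl)methanesulfonamide (O=S(=O)(N(c1ccc(Cl)cn1)S(=O)(=O)C(F)(F)F)C(F)(F)F)
Why: Kinetic deprotonation should occur at the unhindered, methoxy-activated CH2 (lithium chelated by OMe) and not at the tertiary α′-CH, and cold O-triflation of this Z-enolate (enol triflate formation) places H anti to OTf while forestalling Claisen attack on the ester.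

Step 7
Reactants: 12 methyl (3R)-3-[(Z)-2-methoxy-1-(trifluoromethylsulfonyloxy)ethenyl]hexanoate
Product: 13 methyl (3R)-3-(methoxyethynyl)hexanoate
Conditions: KOtBu, THF, −78 °C
Reagents that add atoms: none
Why: Base-induced anti β-elimination of triflate from the alkoxy enol triflate (the alkynyl ether synthesis from α-alkoxy ketones) is fast at −78 °C, where the methyl ester and the propargylic stereocentre should be untouched.

Step 8
Reactants: 14 methyl (S)-3-hydroxybutanoate
Product: 16 methyl (2S,3S)-3-hydroxy-2-methylbutanoate, via dilithium dianion 15 (not isolated)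
Conditions: LiN(iPr)2 (2.2 equiv), THF, −78 to −20 °C; then MeI, DMPU, −78 to 0 °C; NH4Cl
Reagents that add atoms: iodomethane (CI)
Why: Fráter–Seebach alkylation, in which the lithium-chelated dianion is methylated on the face opposite the methyl group of the carbinol carbon, setting the new centre anti to the existing (S) carbinol.

Step 9
Reactants: 16 methyl (2S,3S)-3-hydroxy-2-methylbutanoate
Product: 17 methyl (2S,3S)-3-(tert-butyldimethylsilyloxy)-2-methylbutanoate
Conditions: TBSCl, imidazole, DMF, rt
Reagents that add atoms: tert-butyldimethylsilyl chloride (CC(C)(C)[Si](C)(C)Cl)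
Why: Imidazole-promoted silylation protects the secondary alcohol for the reduction and the later ketene generation.

Step 10
Reactants: 17 methyl (2S,3S)-3-(tert-butyldimethylsilyloxy)-2-methylbutanoate
Product: 18 (2S,3S)-3-(tert-butyldimethylsilyloxy)-2-methylbutanal
Conditions: iBu2AlH, CH2Cl2, −78 °C; aq. KNaC4H4O6 (potassium sodium tartrate)
Reagents that add atoms: none
Why: Partial ester reduction stops at the aldehyde because the aluminium hemiacetal is stable at −78 °C, and the α-stereocentre is not enolised.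

Step 11
Reactants: 18 (2S,3S)-3-(tert-butyldimethylsilyloxy)-2-methylbutanal
Product: 19 benzyl (2E,4R,5S)-5-(tert-butyldimethylsilyloxy)-4-methylhex-2-enoate
Conditions: Ph3P=CHCO2Bn, CH2Cl2, rt
Reagents that add atoms: benzyl (triphenylphosphoranylidene)acetate (O=C(OCc1ccccc1)C=P(c1ccccc1)(c1ccccc1)c1ccccc1)
Why: Wittig olefination with a stabilised ylide should give the E enoate under neutral conditions that do not epimerise the α-branched aldehyde.

Step 12
Reactants: 19 benzyl (2E,4R,5S)-5-(tert-butyldimethylsilyloxy)-4-methylhex-2-enoate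
Product: 20 (4R,5S)-5-(tert-butyldimethylsilyloxy)-4-methylhexanoic acid
Conditions: H2 (1 atm), 10% Pd/C, EtOAc, rt
Reagents that add atoms: none
Why: Catalytic hydrogenation saturates the alkene and hydrogenolyses the benzyl ester in one operation, while the silyl ether survives in an aprotic solvent.

Step 13
Reactants: 21 ethoxyacetylene; 22 prenyl bromide (1-bromo-3-methylbut-2-ene)
Product: 24 1-ethoxy-5-methylhex-4-en-1-yne, via lithium ethoxyacetylide 23 (not isolated)
Conditions: n-BuLi, THF, −78 °C; then 22, DMPU, −78 °C to rt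
Reagents that add atoms: none
Why: C-alkylation of the lithium alkoxyacetylide by the primary allylic bromide (SN2 at the unsubstituted terminus) is a standard route to substituted alkynyl ethers.

Step 14
Reactants: 20 (4R,5S)-5-(tert-butyldimethylsilyloxy)-4-methylhexanoic acid; 24 1-ethoxy-5-methylhex-4-en-1-yne
Product: 27 4-[(2R,3S)-3-(tert-butyldimethylsilyloxy)-2-methylbutyl]-3-ethoxy-2-(3-methylbut-2-enyl)cyclobut-2-en-1-one, via acid chloride 25 (not isolated), via ketene 26 (not isolated)
Conditions: 1-chloro-N,N,2-trimethylprop-1-en-1-amine, CH2Cl2, 0 °C; then slow addition to 24 (1.5 equiv), Et3N, CH2Cl2, rt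
Reagents that add atoms: none
Why: Dehydrochlorination gives the monoalkylketene, which is trapped as it forms by the electron-rich alkynyl ether in a ketene–alkoxyalkyne [2+2] cycloaddition whose polarity joins the ketene carbonyl carbon to the prenyl-bearing alkyne carbon; the new ring stereocentre is uncontrolled and is erased in step 16.

Step 15
Reactants: 27 4-[(2R,3S)-3-(tert-butyldimethylsilyloxy)-2-methylbutyl]-3-ethoxy-2-(3-methylbut-2-enyl)cyclobut-2-en-1-one
Product: 29 (3S,4R)-3,4-dimethyl-8-(3-methylbut-2-enyl)-2-oxabicyclo[4.2.0]oct-1(8)-en-7-one, via hydroxy cyclobutenone 28 (not isolated)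
Conditions: HF·pyridine, THF, 0 °C to rt; then CSA (cat.), PhH, 5 Å MS, 40 °C
Reagents that add atoms: none
Why: After desilylation, acid-catalysed addition–elimination of the secondary alcohol at C3 of the vinylogous ester (alkoxy exchange, 6-exo-trig) closes the pyran ring, driven by sequestration of ethanol, and the carbinol C–O bond is never broken, so its configuration is retained.

Step 16
Reactants: 29 (3S,4R)-3,4-dimethyl-8-(3-methylbut-2-enyl)-2-oxabicyclo[4.2.0]oct-1(8)-en-7-one; 13 methyl (3R)-3-(methoxyethynyl)hexanoate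
Product: 34 methyl (3R)-3-[(2S,3R)-5-hydroxy-7-methoxy-2,3-dimethyl-8-(3-methylbut-2-enyl)chroman-6-yl]hexanoate, via vinylketene 30 (not isolated), via vinylcyclobutenone 31 (not isolated), via dienylketene 32 (not isolated), via cyclohexadienone 33 (not isolated)
Conditions: 13 (1.3 equiv), PhMe, 110 °C then 150 °C (sealed tube); then K2CO3, MeOH, rt
Reagents that add atoms: none
Why: Proposed new method: heating should open 29 by four-electron electrocyclic cleavage of its C7–C6 bond (bicyclic numbering) to the dihydropyranyl vinylketene 30, which adds alkynyl ether 13 in a [2+2] cycloaddition (chroman bonds C5–C6 and C7–C8), after which adduct 31 opens in a second four-electron step to dienylketene 32, closes by six-electron electrocyclisation (bond C4a–C5) to cyclohexadienone 33 and tautomerises to the phenol. The closest known reaction type is the Danheiser benzannulation of 3-alkyl- and 3-aryl-cyclobutenones with alkoxy- and siloxyalkynes; what is new is a ring-fused 3-alkoxycyclobutenone, whose vinylogous-ester conjugation may raise the temperature needed for the first opening. Ring A is closed by a 6π electrocyclisation of the s-cis dienylketene followed by enolisation, with the pyran ring carried through intact. No stereocentre is created: the ring-fusion carbon of 29 and the quaternary carbon of 31 both end up sp2, and the three existing stereocentres are spectators under these neutral thermal conditions. The step needs one regiochemical outcome, the side chain at C6 between OH and OMe, and this is secured by the polarisation of the alkynyl ether, whose carbon remote from OMe bonds to the ketene carbonyl carbon, while the pyran ring forces the ring CH2 outward in the first opening so that H points inward for the electrocyclisation. The closing K2CO3/MeOH treatment returns any aryl ester or dihydrocoumarin formed at high temperature to 34.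

Step 17
Reactants: 34 methyl (3R)-3-[(2S,3R)-5-hydroxy-7-methoxy-2,3-dimethyl-8-(3-methylbut-2-enyl)chroman-6-yl]hexanoate
Product: 36 (3R)-3-[(2S,3R)-5-hydroxy-7-methoxy-2,3-dimethyl-8-(3-methylbut-2-enyl)chroman-6-yl]hexanoic acid, via dilithium salt 35 (not isolated)
Conditions: LiOH, THF/MeOH/H2O, rt; then 0.5 M HCl to pH 3–4, 0 °C, immediate extraction
Reagents that add atoms: lithium hydroxide ([Li+].[OH-])
Why: Ester saponification also reopens any dihydrocoumarin, and cold acidification only to pH 3–4 should release the hydroxy acid before it can lactonise; no stereocentre is affected.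

**Compound list**
1 | (S)-4-benzyloxazolidin-2-one | O=C1N[C@@H](Cc2ccccc2)CO1 | starting material
2 | pentanoyl chloride | CCCCC(Cl)=O | starting material
3 | (S)-4-benzyl-3-pentanoyloxazolidin-2-one | CCCCC(=O)N1[C@@H](Cc2ccccc2)COC1=O | intermediate
4 | methyl bromoacetate | COC(=O)CBr | starting material
5 | sodium (Z)-enolate of 3 | CCC/C=C(\[O-])N1[C@@H](Cc2ccccc2)COC1=O.[Na+] | intermediate
6 | methyl (3R)-3-{[(4S)-4-benzyl-2-oxo-1,3-oxazolidin-3-yl]carbonyl}hexanoate | CCC[C@H](CC(=O)OC)C(=O)N1[C@@H](Cc2ccccc2)COC1=O | intermediate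
7 | (2R)-2-(2-methoxy-2-oxoethyl)pentanoic acid | CCC[C@H](CC(=O)OC)C(=O)O | intermediate
8 | methyl (3R)-3-{[(2-methylpropoxy)carbonyl]oxycarbonyl}hexanoate (mixed anhydride) | CCC[C@H](CC(=O)OC)C(=O)OC(=O)OCC(C)C | intermediate
9 | methyl (3R)-3-(2-diazoacetyl)hexanoate | CCC[C@H](CC(=O)OC)C(=O)C=[N+]=[N-] | intermediate
10 | methyl (3R)-3-(2-methoxyacetyl)hexanoate | CCC[C@H](CC(=O)OC)C(=O)COC | intermediate
11 | lithium (Z)-enolate of 10 | CCC[C@H](CC(=O)OC)/C([O-])=C/OC.[Li+] | intermediate
12 | methyl (3R)-3-[(Z)-2-methoxy-1-(trifluoromethylsulfonyloxy)ethenyl]hexanoate | CCC[C@H](CC(=O)OC)/C(OS(=O)(=O)C(F)(F)F)=C/OC | intermediate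
13 | methyl (3R)-3-(methoxyethynyl)hexanoate | CCC[C@H](CC(=O)OC)C#COC | intermediate
14 | methyl (S)-3-hydroxybutanoate | C[C@H](O)CC(=O)OC | starting material
15 | dilithium alkoxide-enolate of 14 | C[C@H]([O-])/C=C(\[O-])OC.[Li+].[Li+] | intermediate
16 | methyl (2S,3S)-3-hydroxy-2-methylbutanoate | C[C@H](O)[C@H](C)C(=O)OC | intermediate
17 | methyl (2S,3S)-3-(tert-butyldimethylsilyloxy)-2-methylbutanoate | C[C@H](O[Si](C)(C)C(C)(C)C)[C@H](C)C(=O)OC | intermediate
18 | (2S,3S)-3-(tert-butyldimethylsilyloxy)-2-methylbutanal | C[C@H](O[Si](C)(C)C(C)(C)C)[C@H](C)C=O | intermediate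
19 | benzyl (2E,4R,5S)-5-(tert-butyldimethylsilyloxy)-4-methylhex-2-enoate | C[C@H](O[Si](C)(C)C(C)(C)C)[C@H](C)/C=C/C(=O)OCc1ccccc1 | intermediate
20 | (4R,5S)-5-(tert-butyldimethylsilyloxy)-4-methylhexanoic acid | C[C@H](O[Si](C)(C)C(C)(C)C)[C@H](C)CCC(=O)O | intermediate
21 | ethoxyacetylene | CCOC#C | starting material
22 | prenyl bromide (1-bromo-3-methylbut-2-ene) | CC(C)=CCBr | starting material
23 | lithium ethoxyacetylide | CCOC#C[Li] | intermediate
24 | 1-ethoxy-5-methylhex-4-en-1-yne | CCOC#CCC=C(C)C | intermediate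
25 | (4R,5S)-5-(tert-butyldimethylsilyloxy)-4-methylhexanoyl chloride | C[C@H](O[Si](C)(C)C(C)(C)C)[C@H](C)CCC(Cl)=O | intermediate
26 | (4R,5S)-5-(tert-butyldimethylsilyloxy)-4-methylhex-1-en-1-one (ketene) | C[C@H](O[Si](C)(C)C(C)(C)C)[C@H](C)CC=C=O | intermediate
27 | 4-[(2R,3S)-3-(tert-butyldimethylsilyloxy)-2-methylbutyl]-3-ethoxy-2-(3-methylbut-2-enyl)cyclobut-2-en-1-one (C4 epimers) | CCOC1=C(CC=C(C)C)C(=O)C1C[C@@H](C)[C@H](C)O[Si](C)(C)C(C)(C)C | intermediate
28 | 3-ethoxy-4-[(2R,3S)-3-hydroxy-2-methylbutyl]-2-(3-methylbut-2-enyl)cyclobut-2-en-1-one (C4 epimers) | CCOC1=C(CC=C(C)C)C(=O)C1C[C@@H](C)[C@H](C)O | intermediate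
29 | (3S,4R)-3,4-dimethyl-8-(3-methylbut-2-enyl)-2-oxabicyclo[4.2.0]oct-1(8)-en-7-one (C6 epimers) | O=C1C(CC=C(C)C)=C2O[C@@H](C)[C@H](C)CC12 | intermediate
30 | 2-[(2S,3R)-2,3-dimethyl-3,4-dihydro-2H-pyran-6-yl]-5-methylhexa-1,4-dien-1-one (vinylketene) | O=C=C(CC=C(C)C)C1=CC[C@@H](C)[C@H](C)O1 | intermediate
31 | methyl (3R)-3-{3-[(2S,3R)-2,3-dimethyl-3,4-dihydro-2H-pyran-6-yl]-2-methoxy-3-(3-methylbut-2-enyl)-4-oxocyclobut-1-en-1-yl}hexanoate | CCC[C@H](CC(=O)OC)C1=C(OC)C(CC=C(C)C)(C2=CC[C@@H](C)[C@H](C)O2)C1=O | intermediate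
32 | dienylketene from ring opening of 31 | CCC[C@H](CC(=O)OC)C(=C=O)C(OC)=C(CC=C(C)C)C1=CC[C@@H](C)[C@H](C)O1 | intermediate
33 | cyclohexadienone tautomer of 34 (4a-H) | CCC[C@H](CC(=O)OC)C1=C(OC)C(CC=C(C)C)=C2O[C@@H](C)[C@H](C)CC2C1=O | intermediate
34 | methyl (3R)-3-[(2S,3R)-5-hydroxy-7-methoxy-2,3-dimethyl-8-(3-methylbut-2-enyl)chroman-6-yl]hexanoate | CCC[C@H](CC(=O)OC)c1c(O)c2c(c(CC=C(C)C)c1OC)O[C@@H](C)[C@H](C)C2 | intermediate
35 | dilithium carboxylate-phenolate of 36 | CCC[C@H](CC(=O)[O-])c1c([O-])c2c(c(CC=C(C)C)c1OC)O[C@@H](C)[C@H](C)C2.[Li+].[Li+] | intermediate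
36 | (3R)-3-[(2S,3R)-5-hydroxy-7-methoxy-2,3-dimethyl-8-(3-methylbut-2-enyl)chroman-6-yl]hexanoic acid | CCC[C@H](CC(=O)O)c1c(O)c2c(c(CC=C(C)C)c1OC)O[C@@H](C)[C@H](C)C2 | target

**Step count**
Total: 17 steps. Longest linear sequence: 9 steps (steps 1–7, 16, 17; equally steps 8–12, 14–17).

**Steps most likely to fail**

1. Step 16 (proposed new method). The fused vinylogous ester may resist electrocyclic opening until temperatures at which the partners decompose, or the vinylketene may dimerise faster than it adds the hindered α-branched alkyne. The fallback uses the known photochemical Wolff variant of the benzannulation, which generates the same vinylketene at room temperature from an α-diazo ketone. It sets out from 20 and returns at 34. HF·pyridine and then catalytic TsOH should convert 20 into (5R,6S)-5,6-dimethyltetrahydro-2H-pyran-2-one F1. iBu2AlH at −78 °C gives (5R,6S)-5,6-dimethyltetrahydro-2H-pyran-2-ol F2, and MsCl/Et3N dehydrates it to (2S,3R)-2,3-dimethyl-3,4-dihydro-2H-pyran F3. t-BuLi (THF, −78 to 0 °C) gives the 6-lithiodihydropyran F4, which is acylated by N-methoxy-N,5-dimethylhex-4-enamide F5 (from 5-methylhex-4-enoic acid, carbonyldiimidazole and MeNHOMe·HCl) to the dihydropyranyl ketone F6. LiN(SiMe3)2/CF3CO2CH2CF3 gives its 2-trifluoroacetyl derivative F7, and MsN3/Et3N/H2O in MeCN gives the α-diazo ketone F8 by detrifluoroacetylative diazo transfer. Irradiation of F8 with 13 (Pyrex-filtered mercury lamp, CH2Cl2, rt) causes Wolff rearrangement with migration of the dihydropyranyl group to vinylketene 30. Brief heating at 80–110 °C then completes the cascade through 31–33 to 34.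

2. Step 15. The alkoxy exchange may stall at equilibrium, or the vinylogous ester may hydrolyse or ring-open under acid, because the bicyclic product is more strained than 28. The fallback makes the ring closure an irreversible anionic addition–elimination by using a phenoxide leaving group. It sets out from 20 (with 22 for the alkyne) and returns at 29. Phenol and trichloroethylene (K2CO3, DMF, 70 °C) give (E)-1,2-dichlorovinyl phenyl ether F9. n-BuLi (2.2 equiv, THF, −78 °C) gives lithium phenoxyacetylide F10, and alkylation with 22 in DMPU gives (5-methylhex-4-en-1-ynyl) phenyl ether F11. The [2+2] of F11 with ketene 26, generated from 20 as in step 14, gives the 3-phenoxycyclobutenone F12. Bu4NF (THF, 0 °C) removes the silyl group, and the oxygen of the free alcohol F13 displaces phenoxide at C3 in the same flask to give 29.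

3. Step 6. Deprotonation may compete at the α′ methine (a regioisomeric triflate and proton exchange at the stereocentre), or the enolate may close onto the ester in a Claisen reaction during triflation. The fallback fixes the position of the enol double bond by where a halogen sits, without a strong base. It sets out from 9 and returns at 13. t-BuOCl in MeOH/CH2Cl2 at −20 °C converts 9 into methyl (3R)-3-(2-chloro-2-methoxyacetyl)hexanoate F14. A Perkow reaction with P(OEt)3 (PhMe, 60–80 °C) gives the enol phosphate methyl (3R)-3-[1-(diethoxyphosphoryloxy)-2-methoxyethenyl]hexanoate F15. KOtBu or KN(SiMe3)2 (THF, −78 to −40 °C) then eliminates phosphate to give 13.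

**Further compounds**
F1 | step 16 | (5R,6S)-5,6-dimethyltetrahydro-2H-pyran-2-one | O=C1CC[C@@H](C)[C@H](C)O1
F2 | step 16 | (5R,6S)-5,6-dimethyltetrahydro-2H-pyran-2-ol | OC1CC[C@@H](C)[C@H](C)O1
F3 | step 16 | (2S,3R)-2,3-dimethyl-3,4-dihydro-2H-pyran | C1=CC[C@@H](C)[C@H](C)O1
F4 | step 16 | [(2S,3R)-2,3-dimethyl-3,4-dihydro-2H-pyran-6-yl]lithium | [Li]C1=CC[C@@H](C)[C@H](C)O1
F5 | step 16 | N-methoxy-N,5-dimethylhex-4-enamide | CON(C)C(=O)CCC=C(C)C
F6 | step 16 | 1-[(2S,3R)-2,3-dimethyl-3,4-dihydro-2H-pyran-6-yl]-5-methylhex-4-en-1-one | O=C(CCC=C(C)C)C1=CC[C@@H](C)[C@H](C)O1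
F7 | step 16 | 1-[(2S,3R)-2,3-dimethyl-3,4-dihydro-2H-pyran-6-yl]-5-methyl-2-(trifluoroacetyl)hex-4-en-1-one | O=C(C(CC=C(C)C)C(=O)C(F)(F)F)C1=CC[C@@H](C)[C@H](C)O1
F8 | step 16 | 2-diazo-1-[(2S,3R)-2,3-dimethyl-3,4-dihydro-2H-pyran-6-yl]-5-methylhex-4-en-1-one | O=C(C(=[N+]=[N-])CC=C(C)C)C1=CC[C@@H](C)[C@H](C)O1
F9 | step 15 | [(E)-1,2-dichloroethenyl]oxybenzene | Cl/C=C(/Cl)Oc1ccccc1
F10 | step 15 | lithium phenoxyacetylide | [Li]C#COc1ccccc1
F11 | step 15 | (5-methylhex-4-en-1-yn-1-yl)oxybenzene | CC(C)=CCC#COc1ccccc1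
F12 | step 15 | 4-[(2R,3S)-3-(tert-butyldimethylsilyloxy)-2-methylbutyl]-2-(3-methylbut-2-enyl)-3-phenoxycyclobut-2-en-1-one | CC(C)=CCC1=C(Oc2ccccc2)C(C[C@@H](C)[C@H](C)O[Si](C)(C)C(C)(C)C)C1=O
F13 | step 15 | 4-[(2R,3S)-3-hydroxy-2-methylbutyl]-2-(3-methylbut-2-enyl)-3-phenoxycyclobut-2-en-1-one | CC(C)=CCC1=C(Oc2ccccc2)C(C[C@@H](C)[C@H](C)O)C1=O
F14 | step 6 | methyl (3R)-3-(2-chloro-2-methoxyacetyl)hexanoate | CCC[C@H](CC(=O)OC)C(=O)C(Cl)OC
F15 | step 6 | methyl (3R)-3-[1-(diethoxyphosphoryloxy)-2-methoxyethenyl]hexanoate | CCC[C@H](CC(=O)OC)C(OP(=O)(OCC)OCC)=COC
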